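**Retrosynthetic overview**
1. No ring is formed. Both benzene rings are bought: ring B comes from guaiacol 1 (through 2-bromo-6-methoxyphenol 2) and ring A from 5-bromovanillin 3 (through benzylic alcohol 4).
2. The key disconnection is one aryl–CH2 bond. The phenolate of 2 adds through its para carbon, in a 1,6-Michael addition, to p-quinone methide 5 released from 4. This gives bisphenol 7 by way of dienone 6.
3. The two remaining C–Br bonds are made late, on tetramethyl ether 8, para to each 5-OMe group, to give 9.
4. The last disconnection is the four O–CH3 bonds. BBr3 cleaves them (through boronate 10) and frees both catechols of target 11.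

Assumption: the target has no stereocentre and is achiral, so "single enantiomer" calls for no stereocontrol.

**Step 1**
Reactants: 1 guaiacol (2-methoxyphenol)
Product: 2 2-bromo-6-methoxyphenol
Conditions: NBS (1.0 equiv, slow addition), diisopropylamine (10 mol %), CH2Cl2, 0 °C to rt
Reagents that add atoms: N-bromosuccinimide, O=C1CCC(=O)N1Br
Why: This is an amine-catalysed, ortho-selective electrophilic aromatic bromination (Fujisaki-type NBS bromination), in which the N-bromoamine formed in the flask is hydrogen-bonded to the phenol OH and delivers bromine to the only free ortho carbon (C6) rather than to the para carbon.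

**Step 2**
Reactants: 3 5-bromovanillin (3-bromo-4-hydroxy-5-methoxybenzaldehyde)
Product: 4 5-bromovanillyl alcohol (2-bromo-4-(hydroxymethyl)-6-methoxyphenol)
Conditions: NaBH4 (0.5 equiv), 1 M aq NaOH (1.1 equiv), 0 °C to rt, 1 h; then 1 M HCl to pH 6, 0 °C
Reagents that add atoms: none
Why: Carbonyl hydride reduction with NaBH4 is chemoselective for the aldehyde, leaves the aryl bromide and methyl ether alone, and the cold near-neutral quench keeps the ionisable p-hydroxybenzyl alcohol intact.

**Step 3 (key step)**
Reactants: 4 5-bromovanillyl alcohol; 2 2-bromo-6-methoxyphenol (1.1 equiv)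
Product: 7 bis(3-bromo-4-hydroxy-5-methoxyphenyl)methane, via p-quinone methide 5 (not isolated), via dienone adduct 6 (not isolated)
Conditions: NaOH (2.5 equiv, 1 M), degassed H2O, N2, sealed vessel, 130 °C, 16 h; then 2 M HCl, 0 °C
Reagents that add atoms: none
Why: This is an intermolecular 1,6-Michael (vinylogous conjugate) addition in which the phenolate of 4 expels hydroxide to give the extended enone 5, the phenolate of 2 acts as an extended enolate that can bond only through its para carbon because both ortho carbons are blocked, O-alkylation is reversible under these conditions, and tautomerisation of 6 to the phenol makes the C–C bond permanent (the C4 stereocentre of 6 is lost, so none remains).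

**Step 4**
Reactants: 7 bis(3-bromo-4-hydroxy-5-methoxyphenyl)methane
Product: 8 bis(3-bromo-4,5-dimethoxyphenyl)methane
Conditions: MeI (3 equiv), K2CO3 (4 equiv), DMF, N2, rt to 40 °C, 12 h
Reagents that add atoms: iodomethane, CI
Why: Williamson ether synthesis (SN2 on MeI by the two phenolates) caps the free phenols, so that bromine in the next step can neither attack ipso at the carbon para to a free OH (C–C cleavage) nor oxidise the bisphenol to a quinone methide.

**Step 5**
Reactants: 8 bis(3-bromo-4,5-dimethoxyphenyl)methane
Product: 9 bis(2,3-dibromo-4,5-dimethoxyphenyl)methane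
Conditions: Br2 (2.3 equiv), AcOH, rt, dark, 12 h
Reagents that add atoms: bromine, BrBr
Why: In this twofold electrophilic aromatic bromination the 4-OMe group of each ring is twisted out of conjugation by its two ortho neighbours, so the coplanar 5-OMe group directs para to C2 (the same outcome as 5-bromovanillin going to 5,6-dibromovanillin), while the polar medium and the dark suppress radical bromination of the CH2 bridge.

**Step 6**
Reactants: 9 bis(2,3-dibromo-4,5-dimethoxyphenyl)methane
Product: 11 bis(2,3-dibromo-4,5-dihydroxyphenyl)methane (target CNP0260813.0), via cyclic bromoboronate 10 (not isolated)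
Conditions: BBr3 (6 equiv), CH2Cl2, N2, 0 °C to rt, 24 h; then ice-water
Reagents that add atoms: none
Why: BBr3-mediated aryl methyl ether cleavage (Lewis acid complexation at oxygen, then SN2 attack of bromide on methyl) removes all four methyl groups without touching the C–Br bonds or the CH2 bridge, and water hydrolyses catechol boronate 10 to the free bis-catechol.

**Compound list**
1 | guaiacol (2-methoxyphenol) | COc1ccccc1O | starting material
2 | 2-bromo-6-methoxyphenol | COc1cccc(Br)c1O | intermediate
3 | 5-bromovanillin (3-bromo-4-hydroxy-5-methoxybenzaldehyde) | COc1cc(C=O)cc(Br)c1O | starting material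
4 | 5-bromovanillyl alcohol (2-bromo-4-(hydroxymethyl)-6-methoxyphenol) | COc1cc(CO)cc(Br)c1O | intermediate
5 | 2-bromo-6-methoxy-4-methylidenecyclohexa-2,5-dien-1-one (p-quinone methide) | C=C1C=C(Br)C(=O)C(OC)=C1 | intermediate (not isolated)
6 | 2-bromo-4-[(3-bromo-4-hydroxy-5-methoxyphenyl)methyl]-6-methoxycyclohexa-2,5-dien-1-one (racemic at C4, transient) | COC1=CC(Cc2cc(Br)c(O)c(OC)c2)C=C(Br)C1=O | intermediate (not isolated)
7 | bis(3-bromo-4-hydroxy-5-methoxyphenyl)methane | COc1cc(Cc2cc(Br)c(O)c(OC)c2)cc(Br)c1O | intermediate
8 | bis(3-bromo-4,5-dimethoxyphenyl)methane | COc1cc(Cc2cc(Br)c(OC)c(OC)c2)cc(Br)c1OC | intermediate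
9 | bis(2,3-dibromo-4,5-dimethoxyphenyl)methane | COc1cc(Cc2cc(OC)c(OC)c(Br)c2Br)c(Br)c(Br)c1OC | intermediate
10 | 6,6'-methylenebis(2,4,5-tribromo-1,3,2-benzodioxaborole) | BrB1Oc2cc(Cc3cc4OB(Br)Oc4c(Br)c3Br)c(Br)c(Br)c2O1 | intermediate (not isolated)
11 | bis(2,3-dibromo-4,5-dihydroxyphenyl)methane (achiral) | Oc1cc(Cc2cc(O)c(O)c(Br)c2Br)c(Br)c(Br)c1O | target

**Total steps:** 6. **Longest linear sequence:** 5 (1 → 2 → 7 → 8 → 9 → 11, or 3 → 4 → 7 → 8 → 9 → 11).

**Steps most likely to fail**

The first risk is step 3. Loss of hydroxide from the bromine-bearing phenolate may be slow, and benzyl aryl ethers or oligomers may build up. Any self-attack of 4 at its own para carbon only releases formaldehyde. That formaldehyde hydroxymethylates 2 back to 4, so this side path still ends at 7.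

- The fallback gives up the conjugate addition and builds the diaryl carbon by Friedel–Crafts acylation.
- It sets out from 1, which is O-methylated (MeI, K2CO3) to veratrole F1.
- F1 is acylated with commercial 3,4-dimethoxybenzoic acid in polyphosphoric acid at 80 °C to bis(3,4-dimethoxyphenyl)methanone F2.
- Excess Br2 in warm AcOH gives bis(2,3-dibromo-4,5-dimethoxyphenyl)methanone F3.
- NaBH4 in THF/MeOH gives bis(2,3-dibromo-4,5-dimethoxyphenyl)methanol F4.
- Ionic deoxygenation with Et3SiH in CF3CO2H/CH2Cl2 brings the sequence back to the route at 9.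

The second risk is step 5. Some attack at C6, radical bromination of the bridge, or ipso cleavage could occur.

- The fallback puts all four bromines in place before the coupling.
- It sets out from 3, which is brominated (Br2, Fe powder as catalyst, AcOH, heat) to 5,6-dibromovanillin F5.
- NaBH4 in aq NaOH reduces F5 to 5,6-dibromovanillyl alcohol F6.
- Heating F6 alone in degassed aq NaOH at 130 °C forms the dibromo p-quinone methide F7.
- A second phenolate of F6 adds to F7 through its own para (ipso) carbon to give the ipso dienone adduct F8.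
- F8 loses formaldehyde by retro-aldol cleavage, as syringyl alcohol is known to do in hot alkali, and gives bis(2,3-dibromo-4-hydroxy-5-methoxyphenyl)methane F9.
- BBr3 under the step 6 conditions converts F9 into 10, where the fallback rejoins the route, and then into 11.

The third risk is step 1. 4-Bromoguaiacol or dibromide may be hard to separate from 2.

- The fallback replaces electrophilic bromination by directed ortho-metalation.
- It sets out from 1, which is protected (MOMCl, iPr2NEt, CH2Cl2) as 1-methoxy-2-(methoxymethoxy)benzene F10.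
- n-BuLi in THF at 0 °C lithiates F10 next to the stronger directing OMOM group to give [3-methoxy-2-(methoxymethoxy)phenyl]lithium F11.
- 1,2-Dibromoethane at −78 °C gives 1-bromo-3-methoxy-2-(methoxymethoxy)benzene F12.
- HCl in MeOH removes the acetal, and the fallback comes back to the route at 2.
- Compound 2 is also sold commercially, which is a further way around this step.

**Further compounds**
F1 | step 3 | veratrole (1,2-dimethoxybenzene) | COc1ccccc1OC
F2 | step 3 | bis(3,4-dimethoxyphenyl)methanone | COc1ccc(cc1OC)C(=O)c1ccc(OC)c(OC)c1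
F3 | step 3 | bis(2,3-dibromo-4,5-dimethoxyphenyl)methanone | COc1cc(C(=O)c2cc(OC)c(OC)c(Br)c2Br)c(Br)c(Br)c1OC
F4 | step 3 | bis(2,3-dibromo-4,5-dimethoxyphenyl)methanol | COc1cc(C(O)c2cc(OC)c(OC)c(Br)c2Br)c(Br)c(Br)c1OC
F5 | step 5 | 5,6-dibromovanillin (2,3-dibromo-4-hydroxy-5-methoxybenzaldehyde) | COc1cc(C=O)c(Br)c(Br)c1O
F6 | step 5 | 5,6-dibromovanillyl alcohol (2,3-dibromo-4-(hydroxymethyl)-6-methoxyphenol) | COc1cc(CO)c(Br)c(Br)c1O
F7 | step 5 | 2,3-dibromo-6-methoxy-4-methylidenecyclohexa-2,5-dien-1-one | C=C1C=C(OC)C(=O)C(Br)=C1Br
F8 | step 5 | 2,3-dibromo-4-[(2,3-dibromo-4-hydroxy-5-methoxyphenyl)methyl]-4-(hydroxymethyl)-6-methoxycyclohexa-2,5-dien-1-one (racemic, transient) | COC1=CC(CO)(Cc2cc(OC)c(O)c(Br)c2Br)C(Br)=C(Br)C1=O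
F9 | step 5 | bis(2,3-dibromo-4-hydroxy-5-methoxyphenyl)methane | COc1cc(Cc2cc(OC)c(O)c(Br)c2Br)c(Br)c(Br)c1O
F10 | step 1 | 1-methoxy-2-(methoxymethoxy)benzene | COCOc1ccccc1OC
F11 | step 1 | [3-methoxy-2-(methoxymethoxy)phenyl]lithium | [Li]c1cccc(OC)c1OCOC
F12 | step 1 | 1-bromo-3-methoxy-2-(methoxymethoxy)benzene | COCOc1c(Br)cccc1OC
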